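**Retrosynthetic overview**
- Last bond made: the formyl C–C bond at C3 of ring A, the only aromatic C–H of the depside, by Rieche formylation of the free resorcinol depside.
- Before that: the ring B 2-OMe is set by O-methylation after esterification (the depside ester itself masks the 4-OH), and the ring A hydroxyls are carried as benzyl ethers and freed by hydrogenolysis.
- Depside C(=O)–O bond: trifluoroacetic anhydride coupling of 2,4-bis(benzyloxy)-5,6-dimethylbenzoic acid with the 4-OH of methyl 2,4-dihydroxy-3,5,6-trimethylbenzoate.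
- Ring B piece: from methyl 2,4-dihydroxy-3,6-dimethylbenzoate (C5 formylation, then CHO to CH3). Ring A piece: from 4,5-dimethylbenzene-1,3-diol (formylation, benzylation, oxidation).
- No ring is formed: both benzene rings are bought intact (ring B first, ring A second).

Assumption: the target SMILES has no stereocentre, so the compound is achiral and needs no stereocontrol; both starting materials are taken as catalogue chemicals.

**Step 1**
Reactants: 1 methyl 2,4-dihydroxy-3,6-dimethylbenzoate
Product: 3 methyl 5-formyl-2,4-dihydroxy-3,6-dimethylbenzoate, via chloro(methoxy)methyl arene 2 (not isolated)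
Conditions: Cl2CHOMe (1.5 equiv), TiCl4 (3 equiv), CH2Cl2, 0 °C to rt; then ice/1 M HCl
Reagents that add atoms: dichloromethyl methyl ether, COC(Cl)Cl; water, O
Why: Rieche formylation (electrophilic aromatic substitution) can only occur at C5, the single free ring position, which is ortho to the 4-OH and para to the 2-OH; no stereocentre is formed.

**Step 2**
Reactants: 3 methyl 5-formyl-2,4-dihydroxy-3,6-dimethylbenzoate
Product: 5 methyl 2,4-dihydroxy-3,5,6-trimethylbenzoate, via benzylic alcohol 4 (not isolated)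
Conditions: H2 (3 atm), 10% Pd/C, AcOH, cat. HCl, 40 °C
Reagents that add atoms: none
Why: Catalytic hydrogenation/hydrogenolysis of an electron-rich ortho-hydroxy aryl aldehyde proceeds through the benzylic alcohol to the methyl group under acid, leaving the methyl ester and the ring untouched.

**Step 3**
Reactants: 6 4,5-dimethylbenzene-1,3-diol
Product: 8 2,4-dihydroxy-5,6-dimethylbenzaldehyde, via iminium chloride 7 (not isolated)
Conditions: POCl3 (1.2 equiv), DMF, 0 °C to rt; then ice/H2O, 50 °C
Reagents that add atoms: N,N-dimethylformamide, CN(C)C=O; water, O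
Why: Vilsmeier–Haack formylation of a resorcinol goes para to one OH and ortho to the other (C6) rather than to the crowded position between the two hydroxyls, as it does with orcinol.

**Step 4**
Reactants: 8 2,4-dihydroxy-5,6-dimethylbenzaldehyde
Product: 9 2,4-bis(benzyloxy)-5,6-dimethylbenzaldehyde
Conditions: BnBr (2.4 equiv), K2CO3 (3 equiv), DMF, 60 °C
Reagents that add atoms: benzyl bromide, BrCc1ccccc1
Why: Williamson ether synthesis benzylates both phenols, with warming in DMF to drive the hydrogen-bonded 2-OH to completion.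

**Step 5**
Reactants: 9 2,4-bis(benzyloxy)-5,6-dimethylbenzaldehyde
Product: 10 2,4-bis(benzyloxy)-5,6-dimethylbenzoic acid
Conditions: NaClO2, NaH2PO4, 2-methyl-2-butene (excess), t-BuOH/THF/H2O, rt
Reagents that add atoms: NaClO2 (sodium chlorite), [Na+].[O-]Cl=O
Why: Pinnick (Lindgren) oxidation converts the hindered aldehyde to the acid while the alkene scavenger removes hypochlorous acid before it can chlorinate the electron-rich ring; benzyl ethers are inert.

**Step 6**
Reactants: 10 2,4-bis(benzyloxy)-5,6-dimethylbenzoic acid (1.1 equiv); 5 methyl 2,4-dihydroxy-3,5,6-trimethylbenzoate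
Product: 12 methyl 4-{[2,4-bis(benzyloxy)-5,6-dimethylbenzoyl]oxy}-2-hydroxy-3,5,6-trimethylbenzoate, via mixed trifluoroacetic anhydride 11 (not isolated)
Conditions: (CF3CO)2O (4 equiv), dry toluene, rt, 6 h; aq. NaHCO3 work-up
Reagents that add atoms: none
Why: Mixed-anhydride (acylium) depside esterification tolerates the di-ortho-substituted acid and acylates the free 4-OH of 5, whereas the 2-OH is hydrogen-bonded to the ester carbonyl and stays unreacted.

**Step 7**
Reactants: 12 methyl 4-{[2,4-bis(benzyloxy)-5,6-dimethylbenzoyl]oxy}-2-hydroxy-3,5,6-trimethylbenzoate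
Product: 13 methyl 4-{[2,4-bis(benzyloxy)-5,6-dimethylbenzoyl]oxy}-2-methoxy-3,5,6-trimethylbenzoate
Conditions: MeI (3 equiv), K2CO3 (2 equiv), DMF, 40 °C
Reagents that add atoms: iodomethane, CI
Why: Williamson O-methylation of the only free phenol; the depside ester, flanked by four ortho substituents, is too hindered for anhydrous carbonate to cleave.

**Step 8**
Reactants: 13 methyl 4-{[2,4-bis(benzyloxy)-5,6-dimethylbenzoyl]oxy}-2-methoxy-3,5,6-trimethylbenzoate
Product: 14 methyl 4-[(2,4-dihydroxy-5,6-dimethylbenzoyl)oxy]-2-methoxy-3,5,6-trimethylbenzoate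
Conditions: H2 (1 atm), 10% Pd/C, EtOAc, rt
Reagents that add atoms: none
Why: Hydrogenolysis of the two benzyl ethers is selective; aryl and methyl esters, the methyl ether and both rings are unaffected.

**Step 9**
Reactants: 14 methyl 4-[(2,4-dihydroxy-5,6-dimethylbenzoyl)oxy]-2-methoxy-3,5,6-trimethylbenzoate
Product: 16 methyl 4-[(3-formyl-2,4-dihydroxy-5,6-dimethylbenzoyl)oxy]-2-methoxy-3,5,6-trimethylbenzoate, via chloro(methoxy)methyl arene 15 (not isolated)
Conditions: Cl2CHOMe (2 equiv), TiCl4 (4 equiv), CH2Cl2, -10 °C to 0 °C; then ice/1 M HCl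
Reagents that add atoms: dichloromethyl methyl ether, COC(Cl)Cl; water, O
Why: Rieche formylation can only strike C3 of ring A, the sole aromatic C–H in the molecule and doubly ortho-activated by the two hydroxyls; ring B is fully substituted, and the low temperature spares the methyl ether and the esters.

**Compound list**
1 | methyl 2,4-dihydroxy-3,6-dimethylbenzoate | COC(=O)c1c(C)cc(O)c(C)c1O | starting material
2 | methyl 5-[chloro(methoxy)methyl]-2,4-dihydroxy-3,6-dimethylbenzoate (racemic) | COC(Cl)c1c(C)c(C(=O)OC)c(O)c(C)c1O | intermediate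
3 | methyl 5-formyl-2,4-dihydroxy-3,6-dimethylbenzoate | COC(=O)c1c(C)c(C=O)c(O)c(C)c1O | intermediate
4 | methyl 2,4-dihydroxy-5-(hydroxymethyl)-3,6-dimethylbenzoate | COC(=O)c1c(C)c(CO)c(O)c(C)c1O | intermediate
5 | methyl 2,4-dihydroxy-3,5,6-trimethylbenzoate | COC(=O)c1c(C)c(C)c(O)c(C)c1O | intermediate
6 | 4,5-dimethylbenzene-1,3-diol | Cc1cc(O)cc(O)c1C | starting material
7 | N-[(2,4-dihydroxy-5,6-dimethylphenyl)methylidene]-N-methylmethanaminium chloride | C[N+](C)=Cc1c(O)cc(O)c(C)c1C.[Cl-] | intermediate
8 | 2,4-dihydroxy-5,6-dimethylbenzaldehyde | O=Cc1c(O)cc(O)c(C)c1C | intermediate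
9 | 2,4-bis(benzyloxy)-5,6-dimethylbenzaldehyde | O=Cc1c(OCc2ccccc2)cc(OCc2ccccc2)c(C)c1C | intermediate
10 | 2,4-bis(benzyloxy)-5,6-dimethylbenzoic acid | OC(=O)c1c(OCc2ccccc2)cc(OCc2ccccc2)c(C)c1C | intermediate
11 | 2,4-bis(benzyloxy)-5,6-dimethylbenzoic trifluoroacetic anhydride | O=C(OC(=O)C(F)(F)F)c1c(OCc2ccccc2)cc(OCc2ccccc2)c(C)c1C | intermediate
12 | methyl 4-{[2,4-bis(benzyloxy)-5,6-dimethylbenzoyl]oxy}-2-hydroxy-3,5,6-trimethylbenzoate | COC(=O)c1c(C)c(C)c(OC(=O)c2c(C)c(C)c(OCc3ccccc3)cc2OCc2ccccc2)c(C)c1O | intermediate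
13 | methyl 4-{[2,4-bis(benzyloxy)-5,6-dimethylbenzoyl]oxy}-2-methoxy-3,5,6-trimethylbenzoate | COC(=O)c1c(C)c(C)c(OC(=O)c2c(C)c(C)c(OCc3ccccc3)cc2OCc2ccccc2)c(C)c1OC | intermediate
14 | methyl 4-[(2,4-dihydroxy-5,6-dimethylbenzoyl)oxy]-2-methoxy-3,5,6-trimethylbenzoate | COC(=O)c1c(C)c(C)c(OC(=O)c2c(C)c(C)c(O)cc2O)c(C)c1OC | intermediate
15 | methyl 4-({3-[chloro(methoxy)methyl]-2,4-dihydroxy-5,6-dimethylbenzoyl}oxy)-2-methoxy-3,5,6-trimethylbenzoate (racemic) | COC(=O)c1c(C)c(C)c(OC(=O)c2c(C)c(C)c(O)c(C(Cl)OC)c2O)c(C)c1OC | intermediate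
16 | methyl 4-[(3-formyl-2,4-dihydroxy-5,6-dimethylbenzoyl)oxy]-2-methoxy-3,5,6-trimethylbenzoate (CNP0206150.0, achiral) | COC(=O)c1c(C)c(C)c(OC(=O)c2c(C)c(C)c(O)c(C=O)c2O)c(C)c1OC | target

**Totals**
Total step count: 9.
Longest linear sequence: 7 steps (6 to 16 through steps 3, 4, 5, 6, 7, 8 and 9); the ring B branch (steps 1 and 2) joins at step 6.

**Three steps most likely to fail**

Step 6 (depside coupling). Both partners are di-ortho-substituted, the ortho benzyl ether may be lost from the acylium ion, and some acylation at the 2-OH cannot be excluded. The fallback sets out from 10 and 5 and comes back at 12. Acid 10 is converted with oxalyl chloride and catalytic DMF in CH2Cl2 into 2,4-bis(benzyloxy)-5,6-dimethylbenzoyl chloride F1. This isolated acyl chloride then acylates the more acidic, non-chelated 4-OH of 5 under basic conditions (Et3N, catalytic DMAP, CH2Cl2, reflux) to give 12, so the strongly acidic acylium conditions are avoided.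

Step 7 (methylation of the chelated, flanked 2-OH beside the depside ester). The reaction may be slow, and forcing it risks cleaving the depside. The fallback sets out from 5 and comes back at 13, with the methyl ether placed before the esterification. Selective benzylation of the free 4-OH (BnBr 1.05 equiv, K2CO3, acetone, reflux) gives methyl 4-(benzyloxy)-2-hydroxy-3,5,6-trimethylbenzoate F2. Forcing methylation, now with no depside present (MeI, K2CO3, DMF, 60 °C), gives methyl 4-(benzyloxy)-2-methoxy-3,5,6-trimethylbenzoate F3. Hydrogenolysis (H2, Pd/C, EtOAc) gives methyl 4-hydroxy-2-methoxy-3,5,6-trimethylbenzoate F4, which is coupled with 10 by trifluoroacetic anhydride in toluene to reach 13 directly.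

Step 9 (late formylation of the whole depside). TiCl4 may attack the ring B methyl ether or the depside ester, or conversion may stall on the ester-deactivated ring. The fallback sets out from 10 and comes back at 16, with the formyl group installed before the esterification.
- Hydrogenolysis of 10 (H2, Pd/C, EtOAc) gives 2,4-dihydroxy-5,6-dimethylbenzoic acid F5.
- Carboxylate alkylation (BnBr 1.0 equiv, KHCO3, DMF, rt) gives benzyl 2,4-dihydroxy-5,6-dimethylbenzoate F6.
- Magnesium-mediated ortho-formylation (MgCl2, Et3N, paraformaldehyde, MeCN, reflux), which is free of strong Lewis acid, gives benzyl 3-formyl-2,4-dihydroxy-5,6-dimethylbenzoate F7.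
- Brief hydrogenolysis of the benzyl ester (H2 1 atm, Pd/C, EtOAc, stopped after one equivalent) gives 3-formyl-2,4-dihydroxy-5,6-dimethylbenzoic acid F8, whose two hydroxyls are both hydrogen-bonded and need no protection.
- Carbodiimide coupling (DCC, toluene, rt) of F8 with methyl 4-hydroxy-2-methoxy-3,5,6-trimethylbenzoate F4, made as in the step 7 fallback, gives 16.

**Further compounds**
F1 | step 6 | 2,4-bis(benzyloxy)-5,6-dimethylbenzoyl chloride | O=C(Cl)c1c(OCc2ccccc2)cc(OCc2ccccc2)c(C)c1C
F2 | step 7 | methyl 4-(benzyloxy)-2-hydroxy-3,5,6-trimethylbenzoate | COC(=O)c1c(C)c(C)c(OCc2ccccc2)c(C)c1O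
F3 | step 7 | methyl 4-(benzyloxy)-2-methoxy-3,5,6-trimethylbenzoate | COC(=O)c1c(C)c(C)c(OCc2ccccc2)c(C)c1OC
F4 | step 7 | methyl 4-hydroxy-2-methoxy-3,5,6-trimethylbenzoate | COC(=O)c1c(C)c(C)c(O)c(C)c1OC
F5 | step 9 | 2,4-dihydroxy-5,6-dimethylbenzoic acid | OC(=O)c1c(O)cc(O)c(C)c1C
F6 | step 9 | benzyl 2,4-dihydroxy-5,6-dimethylbenzoate | O=C(OCc1ccccc1)c1c(O)cc(O)c(C)c1C
F7 | step 9 | benzyl 3-formyl-2,4-dihydroxy-5,6-dimethylbenzoate | O=Cc1c(O)c(C)c(C)c(C(=O)OCc2ccccc2)c1O
F8 | step 9 | 3-formyl-2,4-dihydroxy-5,6-dimethylbenzoic acid | O=Cc1c(O)c(C)c(C)c(C(=O)O)c1O
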